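The numbers of this flask were chosen freely; the result is computed.

I decide to follow one number through these runs, the starting material left, and to read the share of mono adduct from it.

1. the set-up with the highest share of mono adduct in all that became mono adduct or bis adduct or over-reaction product, at the outlet or at the end ("none" if the first two lie within 2 percentage points) (epsilon / gamma / zeta / eta / none)
2. share of mono adduct in all that became mono adduct or bis adduct or over-reaction product, at the outlet or at the end, epsilon
3. share of mono adduct in all that became mono adduct or bis adduct or over-reaction product, at the outlet or at the end, gamma
4. share of mono adduct in all that became mono adduct or bis adduct or over-reaction product, at the outlet or at the end, zeta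
5. share of mono adduct in all that became mono adduct or bis adduct or over-reaction product, at the outlet or at the end, eta

| flask | starting material | reagent | remark | time |
|---|---|---|---|---|
| epsilon | 5.0 mM | 5.00 mM | a single well-mixed tank run continuously and read at steady state, 15 s in it on average |  |
| gamma | 5.0 mM | 5.00 mM (fed, over 15.0 s) | all but reagent at the start; reagent goes in evenly over 15.0 s, the run ends at 15 s | 15 s |
| zeta | 5.0 mM (fed, over 15.0 s) | 5.00 mM | all but starting material at the start; starting material goes in evenly over 15.0 s, the run ends at 15 s | 15 s |
| eta | 5.0 mM | 5.00 mM | a closed flask charged with all of it at once and left for 15 s | 15 s |

    reagent + mono adduct → bis adduct (k1 = 32 /M/s)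
    starting material + reagent → mono adduct (k2 = 17 /M/s)
    reagent + mono adduct → over-reaction product (k3 = 2.0 /M/s)

- the stated concentrations are those of everything mixed, before any reaction; amounts are the same in each set-up
- the feed brings no volume worth counting
- run time (gamma): 15 s

I carry 2.00 as the attack ratio, the two constants that consume mono adduct summed and divided by the one that forms it, a selectivity factor. Since [reagent] stands in both the forming and the consuming rate, it cancels, so where starting material lies in the flask from the start and nothing leaves, [mono adduct] against [starting material] follows one path however the reagent arrives. With x the fraction of starting material left and u the fraction reacted, this ratio puts mono adduct at x·u, so the share is x itself; that covers eta and gamma, but not epsilon with its outflow or zeta with its fed starting material, which I leave unreckoned.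

The ledger of reagent, charged level with starting material, has u spent on forming mono adduct and u·u on the second attack. The logarithm of x is minus 1.28 times the mean reagent fraction. A mean of half gives x = 52.9 %, and the ledger then leaves 30.6 % of the reagent. Putting that back, with eta's mean midway from full charge and gamma's midway from nothing, gives 43.5 % and 82.3 %. The answers swing, so I take the middle between the first x and each second one: 48.2 % for eta and 67.6 % for gamma, which puts gamma higher than eta.

| Reagent, at the end | eta | gamma |
|---|---|---|
| forming mono adduct | 51.8 % | 32.4 % |
| second attack | 26.8 % | 10.5 % |
| left | 21.4 % | 57.1 % |

The forecast chooses gamma, with 46.8 % for epsilon, 65.3 % for gamma, 55 % for zeta and 50.2 % for eta, on the ground that dosing the reagent “keeps it scarce against a large pool of starting material”. My eta lies lower than the forecast's, and my gamma higher than the forecast's.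

The simulation gives gamma, with 46.8 % for epsilon, 65.5 % for gamma, 55.1 % for zeta and 50.2 % for eta.

In the neighbour, gamma left until 40.0 s, the starting material reads 41 %. Put into the attack ratio, that reading gives a share of 41.2 %, and the ledger leaves 6.72 % of the reagent. That neighbour flask gives a share of 41.2 % and reagent at 6.72 %.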